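## Retrosynthetic overview

1. The butenolide is closed last on a ten-membered α-hydroxy ketone: acetate adds to an O6 2-phosphonoacrylate and the resulting carbanion olefinates the C7 ketone (C7=C11, C13–OAc).
2. The C10 acetate comes from the C1/C10 enol acetate (epoxidation, then 1,2-acyloxy shift); the 4,5-epoxide comes from hydroxyl-directed epoxidation of the Z C4=C5 olefin by C6–OH.
3. The ten-membered ring comes from an eight-membered β-oxy enone by [2+2] photocycloaddition of vinyl propionate across C7=C10 (forms C7–C8 and C9–C10, brings in the C8 propionate), then retro-aldol cleavage of C7–C10.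
4. The eight-membered ring comes from a seven-membered unsaturated lactone (ring-closing metathesis) by a ring-enlarging O-to-carbon acyl shift; the lactone comes from (R)-but-3-ene-1,2-diol (source of C6) and 4-methylpent-4-enoic acid.
5. Ring order: seven-membered lactone → eight-membered carbocycle with cyclic carbonate → cyclobutane → ten-membered ring → epoxide → butenolide.

Assumption: 1, 4, 9 and 16 are bought; labels C1–C15 follow the germacrane numbering of the target (C1 ketone; C4–C5 epoxide; C6 lactone carbinol; C7=C11; C8 propionate; C10 acetate; C12 lactone carbonyl; C13 acetoxymethyl).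

## Route

Step 1
Reactants: 1 (R)-but-3-ene-1,2-diol
Product: 2 (R)-2-hydroxybut-3-enoic acid
Conditions: TEMPO (cat.), NaOCl (cat.), NaClO2, MeCN/pH 6.7 phosphate buffer, 35 °C
Reagents that add atoms: sodium chlorite, [Na+].[O-]Cl=O
Why: TEMPO-catalysed chlorite oxidation (Anelli/Zhao type) takes only the primary alcohol to the acid, so the purchased secondary carbinol (future C6) is untouched.

Step 2
Reactants: 2 (R)-2-hydroxybut-3-enoic acid
Product: 3 (R)-4-hydroxyhex-5-en-3-one
Conditions: EtLi (3.3 equiv), THF/Et2O, −78 → 0 °C; cold aq. HCl quench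
Reagents that add atoms: ethyllithium, [Li]CC
Why: Organolithium addition to a lithium carboxylate (Gilman-type ketone synthesis) stops at the stable gem-diolate, and the stereocenter travels as its lithium alkoxide, which disfavours α-deprotonation.

Step 3
Reactants: 3 (R)-4-hydroxyhex-5-en-3-one; 4 4-methylpent-4-enoic acid
Product: 5 (R)-4-oxohex-1-en-3-yl 4-methylpent-4-enoate
Conditions: N,N'-dicyclohexylcarbodiimide, DMAP (cat.), CH2Cl2, 0 → 23 °C
Reagents that add atoms: none
Why: Steglich esterification of the secondary alcohol; no stereocenter is formed or touched.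

Step 4
Reactants: 5 (R)-4-oxohex-1-en-3-yl 4-methylpent-4-enoate
Product: 6 (R)-5-methyl-7-propanoyl-4,7-dihydro-3H-oxepin-2-one
Conditions: second-generation Grubbs catalyst (5 mol %), toluene, high dilution, 80 °C
Reagents that add atoms: none
Why: Ring-closing metathesis to a seven-membered lactone, whose ring size forces the trisubstituted C4=C5 olefin to be Z.

Step 5
Reactants: 6 (R)-5-methyl-7-propanoyl-4,7-dihydro-3H-oxepin-2-one
Product: 8 (3aR,4Z)-5,9-dimethyl-6,7-dihydro-3aH-cycloocta[d][1,3]dioxole-2,8-dione, via dilithium dione enolate 7 (not isolated)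
Conditions: LiN(SiMe3)2 (2.2 equiv), THF, −78 → −20 °C; 1,1'-carbonyldiimidazole, −20 → 23 °C; AcOH quench
Reagents that add atoms: 1,1'-carbonyldiimidazole, O=C(n1ccnc1)n1ccnc1
Why: Kinetic enolisation of the ethyl ketone at its CH2 (as with Paterson-type α-acyloxy ethyl ketones) triggers a Baker–Venkataraman-type O-to-carbon acyl shift (intramolecular Claisen condensation) that moves the lactone acyl group onto C10 and enlarges the ring to the eight-membered hydroxy-1,3-diketone; the dianion is closed to the five-membered enol carbonate, which fixes the enol on C7 and leaves C6 untouched.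

Step 6
Reactants: 8 (3aR,4Z)-5,9-dimethyl-6,7-dihydro-3aH-cycloocta[d][1,3]dioxole-2,8-dione; 9 vinyl propionate
Product: 10 cyclobutane photoadduct [C8 bonded to C7 and C9 bonded to C10; cis-fused on the H6 face; (8S)-propionyloxy cis to the carbonate oxygen on C7]
Conditions: hν (350 nm, Pyrex), vinyl propionate (10 equiv), MeCN, −20 °C
Reagents that add atoms: none
Why: De Mayo-type enone–alkene [2+2] photocycloaddition with head-to-tail regiochemistry (the oxygen-bearing alkene carbon bonds to the β-carbon C7); the alkene adds to the face of C7=C10 anti to C5 at the C6 stereocenter and the propionyloxy group takes the exo position away from the eight-membered ring, which sets C8 as S.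

Step 7
Reactants: 10 cyclobutane photoadduct
Product: 12 ten-membered enol acetate [C1(OAc)=C10(Me) with C2 and C9 cis; (Z)-C4=C5; (6R)-OH; C7 ketone; (8S)-propionate], via potassium enolate 11 (not isolated)
Conditions: KOSiMe3 (1.1 equiv), THF, −78 → −30 °C; Ac2O (2 equiv), −78 → 0 °C; aq. NaHCO3
Reagents that add atoms: acetic anhydride, CC(=O)OC(C)=O
Why: Proposed new method: the silanolate opens the strained cyclic carbonate, the freed tertiary cyclobutanolate at C7 undergoes strain-driven retro-aldol cleavage of C7–C10 to give the ten-membered 1,5-diketone as its regiodefined C1/C10 potassium enolate, which is O-acetylated in the same flask while O6 stays masked as a silyl carbonate that loses CO2 on work-up; the closest known reactions are the de Mayo retro-aldol after enol ester cleavage and alkoxide opening of cyclic carbonates, and C6 and C8 are not touched.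

Step 8
Reactants: 12 ten-membered enol acetate
Product: 13 epoxy alcohol [(4R,5S)-cis-4,5-epoxide syn to the (6R)-OH; enol acetate and (8S)-propionate as in 12]
Conditions: VO(acac)2 (5 mol %), t-BuOOH (1.5 equiv), CH2Cl2, 0 °C
Reagents that add atoms: tert-butyl hydroperoxide, CC(C)(C)OO
Why: Hydroxyl-directed vanadium-catalysed epoxidation (Sharpless–Michaelson type) delivers oxygen to the Z allylic olefin syn to C6–OH, setting C4 and C5, while the enol acetate has no directing hydroxyl and is left alone.

Step 9
Reactants: 13 epoxy alcohol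
Product: 15 α-acetoxy ketone [(4R,5S,6R,8S,10R); C1 and C7 ketones; 6-OH; 8-propionate; 10-acetate], via acetoxy epoxide 14 (not isolated)
Conditions: dimethyldioxirane (acetone), CH2Cl2, −20 °C; then toluene, 90 °C
Reagents that add atoms: dimethyldioxirane, CC1(C)OO1
Why: Enol ester epoxidation on the open peripheral face (anti to the C7–C8–C9 segment that folds over the other face) followed by thermal enol ester epoxide rearrangement, a 1,2-acyloxy shift with inversion at C10, gives the tertiary acetate with C10 as R.

Step 10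
Reactants: 15 α-acetoxy ketone; 16 2-(diethoxyphosphoryl)acrylic acid
Product: 17 O6 2-(diethoxyphosphoryl)acrylate of 15
Conditions: N,N'-dicyclohexylcarbodiimide, DMAP (5 mol %), CH2Cl2, 0 °C
Reagents that add atoms: none
Why: Steglich esterification of the only free hydroxyl (C6–OH); no stereocenter is changed.

Step 11
Reactants: 17 O6 2-(diethoxyphosphoryl)acrylate of 15
Product: 19 (4R,5S,6S,8S,10R)-10,13-diacetoxy-4,5-epoxy-1-oxo-8-propionyloxygermacr-7(11)-en-12,6-olide (CNP0285168.2), via phosphonate carbanion 18 (not isolated)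
Conditions: KOAc (3 equiv), 18-crown-6 (cat.), MeCN, 23 °C
Reagents that add atoms: potassium acetate, [K+].CC([O-])=O
Why: Michael addition of acetate to the 2-phosphonoacrylate gives a phosphonate carbanion that closes by intramolecular Horner–Wadsworth–Emmons olefination on the C7 ketone, forming the butenolide with its C13 acetoxymethyl group without touching any stereocenter.

## Compound list

1 | (R)-but-3-ene-1,2-diol | OC[C@H](O)C=C | starting material
2 | (R)-2-hydroxybut-3-enoic acid | OC(=O)[C@H](O)C=C | intermediate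
3 | (R)-4-hydroxyhex-5-en-3-one | CCC(=O)[C@H](O)C=C | intermediate
4 | 4-methylpent-4-enoic acid | CC(=C)CCC(=O)O | starting material
5 | (R)-4-oxohex-1-en-3-yl 4-methylpent-4-enoate | CCC(=O)[C@H](OC(=O)CCC(C)=C)C=C | intermediate
6 | (R)-5-methyl-7-propanoyl-4,7-dihydro-3H-oxepin-2-one | CCC(=O)[C@@H]1OC(=O)CCC(C)=C1 | intermediate
7 | dilithium salt of (R,Z)-4-hydroxy-2,6-dimethylcyclooct-5-ene-1,3-dione | [Li+].[Li+].CC1=C([O-])[C@H]([O-])/C=C(C)\CCC1=O | intermediate (not isolated)
8 | (3aR,4Z)-5,9-dimethyl-6,7-dihydro-3aH-cycloocta[d][1,3]dioxole-2,8-dione (eight-membered C7=C10 enone; O6/O7 cyclic carbonate) | O=C1CC/C(C)=C\[C@H]2OC(=O)O/C2=C1\C | intermediate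
9 | vinyl propionate | CCC(=O)OC=C | starting material
10 | cyclobutane photoadduct (C7–C8 and C9–C10 formed; 8S propionate exo) | CCC(=O)O[C@H]1C[C@]2(C)C(=O)CC/C(C)=C\[C@H]3OC(=O)O[C@@]123 | intermediate
11 | potassium C1/C10 enolate of the ten-membered diketone, O6 as trimethylsilyl carbonate | [K+].CCC(=O)O[C@H]1C/C(C)=C([O-])\CC/C(C)=C\[C@@H](OC(=O)O[Si](C)(C)C)C1=O | intermediate (not isolated)
12 | ten-membered enol acetate (6R-OH; C7 ketone; 8S-propionate; Z-C4=C5) | CCC(=O)O[C@H]1C/C(C)=C(OC(C)=O)\CC/C(C)=C\[C@@H](O)C1=O | intermediate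
13 | (4R,5S)-epoxy alcohol of 12 | CCC(=O)O[C@H]1C/C(C)=C(OC(C)=O)\CC[C@@]2(C)O[C@H]2[C@@H](O)C1=O | intermediate
14 | C1–C10 acetoxy epoxide of 13 | CCC(=O)O[C@H]1C[C@]2(C)O[C@]2(OC(C)=O)CC[C@@]3(C)O[C@H]3[C@@H](O)C1=O | intermediate (not isolated)
15 | α-acetoxy ketone (4R,5S,6R,8S,10R) | CCC(=O)O[C@H]1C[C@@](C)(OC(C)=O)C(=O)CC[C@@]2(C)O[C@H]2[C@@H](O)C1=O | intermediate
16 | 2-(diethoxyphosphoryl)acrylic acid | C=C(C(=O)O)P(=O)(OCC)OCC | starting material
17 | O6 2-(diethoxyphosphoryl)acrylate of 15 | CCC(=O)O[C@H]1C[C@@](C)(OC(C)=O)C(=O)CC[C@@]2(C)O[C@H]2[C@@H](OC(=O)C(=C)P(=O)(OCC)OCC)C1=O | intermediate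
18 | potassium phosphonate carbanion from acetate addition to 17 | [K+].CCC(=O)O[C@H]1C[C@@](C)(OC(C)=O)C(=O)CC[C@@]2(C)O[C@H]2[C@@H](OC(=O)[C-](COC(C)=O)P(=O)(OCC)OCC)C1=O | intermediate (not isolated)
19 | (4R,5S,6S,8S,10R)-10,13-diacetoxy-4,5-epoxy-1-oxo-8-propionyloxygermacr-7(11)-en-12,6-olide | CCC(=O)O[C@H]1C[C@@](C)(OC(C)=O)C(=O)CC[C@@]2(C)O[C@H]2[C@H]2OC(=O)C(COC(C)=O)=C12 | target

## Step count and risks

Total steps: 11. Longest linear sequence: 11.

**Step 5 (ring-enlarging acyl shift).** The base may instead deprotonate the acidic allylic C6–H (loss of configuration) or the lactone α-carbon. The fallback sets out from 3 and comes back at 8. Silylation (Et3SiCl, imidazole) gives (R)-4-(triethylsilyloxy)hex-5-en-3-one F1. A boron aldol ((c-C6H11)2BCl, Et3N, then 4-methylpent-4-enal) gives the β-hydroxy ketone F2. Dess–Martin oxidation gives the acyclic 1,3-diketone F3. Ring-closing metathesis then closes the eight-membered ring directly to the silyloxy diketone F4. HF·pyridine frees the hydroxy diketone F5, and 1,1'-carbonyldiimidazole with Et3N closes the carbonate to 8.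

**Step 6 (photocycloaddition).** The eight-membered enone may give mixed regio- or stereoisomers, and the exo preference at C8 may be modest. The fallback sets out from 8 and comes back at 10; it sets C8 by hydride delivery instead of in the cycloaddition. Irradiation with 1,1-diethoxyethylene (regiospecific, no C8 stereocenter) gives the ketal photoadduct F6. Oxalic acid on wet silica gives the cyclobutanone F7. LiBH(s-Bu)3 at −78 °C adds hydride from the exo face to give the endo cyclobutanol F8. Mitsunobu esterification (PPh3, DIAD, propionic acid) inverts C8 and gives 10.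

**Step 7 (proposed new cascade).** The silanolate may attack the propionate, or the enolate may be protonated or C-acylated before O-acetylation. The fallback uses known chemistry, sets out from 10 and comes back at 12. NaOMe in MeOH at −20 °C (the ordinary de Mayo work-up: carbonate methanolysis, retro-aldol, protonation) gives the hydroxy diketone F9. t-BuMe2SiOTf with 2,6-lutidine gives the O6 silyl ether F10. Isopropenyl acetate with TsOH (thermodynamic enol acetylation at the more substituted C10 side of the C1 ketone) gives the silylated enol acetate F11. HF·pyridine then gives 12.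

## Further compounds

F1 | step 5 | (R)-4-(triethylsilyloxy)hex-5-en-3-one | CCC(=O)[C@H](O[Si](CC)(CC)CC)C=C
F2 | step 5 | (3R)-6-hydroxy-5,9-dimethyl-3-(triethylsilyloxy)deca-1,9-dien-4-one (diastereomer mixture at C5 and C6) | C=C(C)CCC(O)C(C)C(=O)[C@H](O[Si](CC)(CC)CC)C=C
F3 | step 5 | (3R)-5,9-dimethyl-3-(triethylsilyloxy)deca-1,9-diene-4,6-dione | C=C(C)CCC(=O)C(C)C(=O)[C@H](O[Si](CC)(CC)CC)C=C
F4 | step 5 | (4R,5Z)-2,6-dimethyl-4-(triethylsilyloxy)cyclooct-5-ene-1,3-dione | CC1C(=O)CC/C(C)=C\[C@@H](O[Si](CC)(CC)CC)C1=O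
F5 | step 5 | (4R,5Z)-4-hydroxy-2,6-dimethylcyclooct-5-ene-1,3-dione | CC1C(=O)CC/C(C)=C\[C@@H](O)C1=O
F6 | step 6 | ketal photoadduct of 8 with 1,1-diethoxyethylene (C8 diethyl ketal) | CCOC1(OCC)C[C@]2(C)C(=O)CC/C(C)=C\[C@H]3OC(=O)O[C@@]123
F7 | step 6 | C8 cyclobutanone | O=C1C[C@]2(C)C(=O)CC/C(C)=C\[C@H]3OC(=O)O[C@@]123
F8 | step 6 | endo C8 cyclobutanol (C8 epimer of the alcohol of 10) | O[C@@H]1C[C@]2(C)C(=O)CC/C(C)=C\[C@H]3OC(=O)O[C@@]123
F9 | step 7 | ten-membered hydroxy diketone (6R-OH; 8S-propionate; C10–H epimers) | CCC(=O)O[C@H]1CC(C)C(=O)CC/C(C)=C\[C@@H](O)C1=O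
F10 | step 7 | O6 tert-butyldimethylsilyl ether of F9 | CCC(=O)O[C@H]1CC(C)C(=O)CC/C(C)=C\[C@@H](O[Si](C)(C)C(C)(C)C)C1=O
F11 | step 7 | O6 tert-butyldimethylsilyl ether of 12 | CCC(=O)O[C@H]1C/C(C)=C(OC(C)=O)\CC/C(C)=C\[C@@H](O[Si](C)(C)C(C)(C)C)C1=O
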